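The dihydropyran ring C is closed last, through the O1–C2 bond. Ring A enters as unprotected, symmetric 2-prenylresorcinol and ring B as its bis-MOM ether, so the two identical aryl halves are told apart without extra steps. The only stereocentre, C3, is set beforehand by copper-catalysed enantioselective protoboration of a 2,3-diarylpropene. The key step, an intramolecular Mitsunobu etherification of the resulting (R)-2,3-diarylpropan-1-ol, exploits the six-atom chain O1–C8a–C4a–C4–C3–C2: the free phenol O1 of ring A displaces the activated primary carbinol C2 (6-exo-tet), forming ring C without touching C3, while MOM-masked O2′ of ring B cannot close a competing dihydrobenzofuran.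

Key step: step 7

Remark: atom labels follow isoflavan numbering (ring C: O1, C2, C3, C4, C4a, C8a; ring A: C4a to C8a; ring B: primed atoms).
Remark (assumption): the facial sense of the protoboration catalyst on alkene 13 is not presumed; the ligand antipode meant in step 6 is the one that delivers the (R)-configured product, both antipodes being accessible.

Step 1
Reactants: 1 resorcinol (benzene-1,3-diol); 2 chloromethyl methyl ether
Product: 3 1,3-bis(methoxymethoxy)benzene
Conditions: NaH, DMF, 0 °C to rt
Reagents that add atoms: chloromethyl methyl ether, COCCl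
Why: Williamson etherification of both phenoxides should give the bis-MOM ether, whose OMOM groups later direct both ortho-lithiations.

Step 2
Reactants: 3 1,3-bis(methoxymethoxy)benzene; 4 prenyl bromide (1-bromo-3-methylbut-2-ene)
Product: 6 1,3-bis(methoxymethoxy)-2-(3-methylbut-2-en-1-yl)benzene, via C2-aryllithium 5 (not isolated)
Conditions: n-BuLi, THF, 0 °C to rt; then CuBr·SMe2 (10 mol %), prenyl bromide, −78 °C to rt
Reagents that add atoms: prenyl bromide, CC(C)=CCBr
Why: Directed ortho-metalation should remove the C2–H flanked by two OMOM groups, and copper-catalysed SN2 alkylation of the aryllithium should install the prenyl group without allylic transposition.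

Step 3
Reactants: 6 1,3-bis(methoxymethoxy)-2-(3-methylbut-2-en-1-yl)benzene
Product: 7 2-(3-methylbut-2-en-1-yl)benzene-1,3-diol (2-prenylresorcinol)
Conditions: HCl (3 M aq.), MeOH, rt to 40 °C
Reagents that add atoms: none
Why: Acid-catalysed acetal exchange with methanol should free both phenols, with mild and short exposure chosen so that the ortho-prenyl phenol does not cyclise to a 2,2-dimethylchroman.

Step 4
Reactants: 6 1,3-bis(methoxymethoxy)-2-(3-methylbut-2-en-1-yl)benzene; 8 triisopropyl borate; 9 2-bromoprop-2-en-1-ol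
Product: 12 2-[2,4-bis(methoxymethoxy)-3-(3-methylbut-2-en-1-yl)phenyl]prop-2-en-1-ol, via C4-aryllithium 10 (not isolated), via lithium aryltriisopropoxyborate 11 (not isolated)
Conditions: n-BuLi, TMEDA, THF, −78 to 0 °C; B(Oi-Pr)3, −78 °C to rt; then Pd(PPh3)4 (5 mol %), 2-bromoprop-2-en-1-ol, K3PO4 (aq.), 60 °C
Reagents that add atoms: 2-bromoprop-2-en-1-ol, OCC(Br)=C
Why: A one-pot directed ortho-metalation, borylation and Suzuki–Miyaura coupling should lithiate C4 next to OMOM and join the resulting borate to the vinyl bromide, giving the 2-arylallyl alcohol that carries ring B.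

Step 5
Reactants: 7 2-(3-methylbut-2-en-1-yl)benzene-1,3-diol (3 equiv, excess recovered); 12 2-[2,4-bis(methoxymethoxy)-3-(3-methylbut-2-en-1-yl)phenyl]prop-2-en-1-ol
Product: 13 4-{2-[2,4-bis(methoxymethoxy)-3-(3-methylbut-2-en-1-yl)phenyl]prop-2-en-1-yl}-2-(3-methylbut-2-en-1-yl)benzene-1,3-diol
Conditions: Pd(OAc)2 (5 mol %), PPh3 (20 mol %), Et3B (30 mol %), THF, 50 °C
Reagents that add atoms: none
Why: In this Tsuji–Trost-type Friedel–Crafts C-allylation with direct use of the allylic alcohol (the hydroxyl of 12 and the C4–H of 7 leave as water), the symmetric 2-aryl-π-allylpalladium electrophile should be attacked by C4 of the resorcinol (C4 and C6 are equivalent and O-allyl ethers re-ionise at zerovalent palladium), which leaves free the ortho hydroxyl that becomes O1.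

Step 6
Reactants: 13 4-{2-[2,4-bis(methoxymethoxy)-3-(3-methylbut-2-en-1-yl)phenyl]prop-2-en-1-yl}-2-(3-methylbut-2-en-1-yl)benzene-1,3-diol; 14 bis(pinacolato)diboron
Product: 16 4-[(2R)-2-[2,4-bis(methoxymethoxy)-3-(3-methylbut-2-en-1-yl)phenyl]-3-hydroxypropyl]-2-(3-methylbut-2-en-1-yl)benzene-1,3-diol, via (R)-alkylboronate 15 (not isolated)
Conditions: CuCl (7.5 mol %), chiral sulfonate-bearing imidazolinium salt (NHC precursor, 7.5 mol %), KOt-Bu (30 mol %), MeOH (2 equiv), THF, −50 to −15 °C; then NaBO3·4H2O, THF/H2O, rt
Reagents that add atoms: sodium perborate (NaBO3), [Na+].[O-]OB=O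
Why: In this NHC–copper-catalysed enantioselective protoboration of a 1,1-disubstituted aryl alkene, Cu–Bpin should add with boron on the terminal CH2 and copper on the benzylic carbon, the ligand-controlled face of addition followed by stereoretentive protonation setting C3, and stereoretentive perborate oxidation of the C–B bond should give the primary alcohol while the trisubstituted prenyl alkenes stay inert.

Step 7
Reactants: 16 4-[(2R)-2-[2,4-bis(methoxymethoxy)-3-(3-methylbut-2-en-1-yl)phenyl]-3-hydroxypropyl]-2-(3-methylbut-2-en-1-yl)benzene-1,3-diol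
Product: 17 (3R)-3-[2,4-bis(methoxymethoxy)-3-(3-methylbut-2-en-1-yl)phenyl]-8-(3-methylbut-2-en-1-yl)-3,4-dihydro-2H-chromen-7-ol
Conditions: PPh3, DIAD, THF (0.01 M), 0 °C to rt
Reagents that add atoms: none
Why: PPh3 and DIAD form the betaine, which deprotonates the phenol and turns the primary C2–OH into an alkoxyphosphonium ion that phenoxide O1 displaces by SN2 with loss of triphenylphosphine oxide. The closest known reaction type is the intramolecular Mitsunobu etherification used to close isoflavans from 2-aryl-3-(2-hydroxyaryl)propan-1-ols. Ring C closes in the 6-exo-tet mode along O1–C8a–C4a–C4–C3–C2. No stereocentre is created: substitution takes place at the CH2 carbon C2, so the C3 configuration fixed in step 6 should be carried over unchanged (descriptor R before and after). The step needs O1 to react in preference to O7, O2′ and O4′: O7 is para to C4a and cannot reach C2 within the molecule (high dilution suppresses intermolecular etherification), and both ring B oxygens are MOM ethers, which blocks the competing 5-exo-tet closure through O2′ to a 3-benzyl-2,3-dihydrobenzofuran. The neutral conditions at 0 °C should also keep the electron-rich ring B from anchimeric participation at C2.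

Step 8
Reactants: 17 (3R)-3-[2,4-bis(methoxymethoxy)-3-(3-methylbut-2-en-1-yl)phenyl]-8-(3-methylbut-2-en-1-yl)-3,4-dihydro-2H-chromen-7-ol
Product: 18 Kanzonol X, 4-[(3R)-7-hydroxy-8-(3-methylbut-2-en-1-yl)-3,4-dihydro-2H-chromen-3-yl]-2-(3-methylbut-2-en-1-yl)benzene-1,3-diol
Conditions: HCl (3 M aq.), MeOH, 40 °C, short reaction time
Reagents that add atoms: none
Why: Acid-catalysed acetal exchange with methanol should remove both MOM groups under the same mild treatment that spares the ortho-prenyl phenol in step 3, and C3 has no pathway to epimerise under these conditions.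

Compound list
1 | resorcinol (benzene-1,3-diol) | Oc1cccc(O)c1 | starting material
2 | chloromethyl methyl ether | COCCl | starting material
3 | 1,3-bis(methoxymethoxy)benzene | COCOc1cccc(OCOC)c1 | intermediate
4 | prenyl bromide (1-bromo-3-methylbut-2-ene) | CC(C)=CCBr | starting material
5 | [2,6-bis(methoxymethoxy)phenyl]lithium | [Li]c1c(OCOC)cccc1OCOC | intermediate (not isolated)
6 | 1,3-bis(methoxymethoxy)-2-(3-methylbut-2-en-1-yl)benzene | COCOc1cccc(OCOC)c1CC=C(C)C | intermediate
7 | 2-(3-methylbut-2-en-1-yl)benzene-1,3-diol (2-prenylresorcinol) | CC(C)=CCc1c(O)cccc1O | intermediate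
8 | triisopropyl borate | CC(C)OB(OC(C)C)OC(C)C | starting material
9 | 2-bromoprop-2-en-1-ol | OCC(Br)=C | starting material
10 | [2,4-bis(methoxymethoxy)-3-(3-methylbut-2-en-1-yl)phenyl]lithium | [Li]c1ccc(OCOC)c(CC=C(C)C)c1OCOC | intermediate (not isolated)
11 | lithium [2,4-bis(methoxymethoxy)-3-(3-methylbut-2-en-1-yl)phenyl]tri(propan-2-yloxy)borate | [Li+].CC(C)O[B-](OC(C)C)(OC(C)C)c1ccc(OCOC)c(CC=C(C)C)c1OCOC | intermediate (not isolated)
12 | 2-[2,4-bis(methoxymethoxy)-3-(3-methylbut-2-en-1-yl)phenyl]prop-2-en-1-ol | C=C(CO)c1ccc(OCOC)c(CC=C(C)C)c1OCOC | intermediate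
13 | 4-{2-[2,4-bis(methoxymethoxy)-3-(3-methylbut-2-en-1-yl)phenyl]prop-2-en-1-yl}-2-(3-methylbut-2-en-1-yl)benzene-1,3-diol | C=C(Cc1ccc(O)c(CC=C(C)C)c1O)c1ccc(OCOC)c(CC=C(C)C)c1OCOC | intermediate
14 | bis(pinacolato)diboron | CC1(C)OB(OC1(C)C)B1OC(C)(C)C(C)(C)O1 | starting material
15 | 4-[(2R)-2-[2,4-bis(methoxymethoxy)-3-(3-methylbut-2-en-1-yl)phenyl]-3-(4,4,5,5-tetramethyl-1,3,2-dioxaborolan-2-yl)propyl]-2-(3-methylbut-2-en-1-yl)benzene-1,3-diol | CC(C)=CCc1c(OCOC)ccc([C@@H](Cc2ccc(O)c(CC=C(C)C)c2O)CB2OC(C)(C)C(C)(C)O2)c1OCOC | intermediate (not isolated)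
16 | 4-[(2R)-2-[2,4-bis(methoxymethoxy)-3-(3-methylbut-2-en-1-yl)phenyl]-3-hydroxypropyl]-2-(3-methylbut-2-en-1-yl)benzene-1,3-diol | CC(C)=CCc1c(OCOC)ccc([C@@H](Cc2ccc(O)c(CC=C(C)C)c2O)CO)c1OCOC | intermediate
17 | (3R)-3-[2,4-bis(methoxymethoxy)-3-(3-methylbut-2-en-1-yl)phenyl]-8-(3-methylbut-2-en-1-yl)-3,4-dihydro-2H-chromen-7-ol | CC(C)=CCc1c(OCOC)ccc([C@@H]2COc3c(ccc(O)c3CC=C(C)C)C2)c1OCOC | intermediate
18 | Kanzonol X, 4-[(3R)-7-hydroxy-8-(3-methylbut-2-en-1-yl)-3,4-dihydro-2H-chromen-3-yl]-2-(3-methylbut-2-en-1-yl)benzene-1,3-diol | CC(C)=CCc1c(O)ccc([C@@H]2COc3c(ccc(O)c3CC=C(C)C)C2)c1O | target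

Total step count: 8

Longest linear sequence: 7 steps (steps 1, 2, 4, 5, 6, 7, 8); step 3 is a one-step branch from compound 6.

Steps most likely to fail

Step 6. The Cu–B addition may discriminate the two alkene faces poorly, because the α-substituent is a benzyl-type CH2 and the ortho OMOM group twists ring B out of conjugation. The two free phenols may also slow turnover by tying up the copper alkoxide. Either process would lower enantiomeric purity or conversion. The fallback sets out from 13 and gives up asymmetric induction: protoboration with an achiral catalyst (CuCl, Xantphos, KOt-Bu, B2pin2, MeOH) should give the racemic boronate F1, which NaBO3·4H2O oxidises to the racemic alcohol F2. The enantiomers of F2 are then separated by preparative chromatography on a chiral stationary phase; the (R)-enantiomer is compound 16, where the route resumes.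

Step 5. O-Allylation may fail to funnel to the C-allyl product, a second allyl group may enter at C6, or the π-allyl complex may attack the prenyl-bearing C2 with loss of aromaticity. The fallback sets out from 7 (in excess) and 12: a Mitsunobu reaction (PPh3, DIAD, THF) should give the mono-allyl aryl ether F3. A thermal aromatic Claisen rearrangement (N,N-diethylaniline, 170–180 °C) then moves the 2-arylallyl group to the only free ortho carbon, which gives compound 13.

Step 4. The base may deprotonate the doubly activated benzylic–allylic CH2 of the prenyl group (lateral lithiation) instead of C4–H, and the electron-rich borate may lose boron by protonation before it couples. The fallback sets out from 3 and fixes the lithiation site with a halogen. Bromination with NBS (MeCN, 0 °C) should give the 4-bromo derivative F4. LiN(i-Pr)2 (THF, −78 °C) then lithiates the position between the two OMOM groups to give the aryllithium F5, which prenyl bromide 4 (CuBr·SMe2 cat.) alkylates to the aryl bromide F6. Bromine–lithium exchange (n-BuLi, −78 °C) gives aryllithium 10, where the route resumes.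

Further compounds
F1 | step 6 | racemic 4-[2-[2,4-bis(methoxymethoxy)-3-(3-methylbut-2-en-1-yl)phenyl]-3-(4,4,5,5-tetramethyl-1,3,2-dioxaborolan-2-yl)propyl]-2-(3-methylbut-2-en-1-yl)benzene-1,3-diol | CC(C)=CCc1c(OCOC)ccc(C(Cc2ccc(O)c(CC=C(C)C)c2O)CB2OC(C)(C)C(C)(C)O2)c1OCOC
F2 | step 6 | racemic 4-[2-[2,4-bis(methoxymethoxy)-3-(3-methylbut-2-en-1-yl)phenyl]-3-hydroxypropyl]-2-(3-methylbut-2-en-1-yl)benzene-1,3-diol | CC(C)=CCc1c(OCOC)ccc(C(Cc2ccc(O)c(CC=C(C)C)c2O)CO)c1OCOC
F3 | step 5 | 3-({2-[2,4-bis(methoxymethoxy)-3-(3-methylbut-2-en-1-yl)phenyl]prop-2-en-1-yl}oxy)-2-(3-methylbut-2-en-1-yl)phenol | C=C(COc1cccc(O)c1CC=C(C)C)c1ccc(OCOC)c(CC=C(C)C)c1OCOC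
F4 | step 4 | 1-bromo-2,4-bis(methoxymethoxy)benzene | COCOc1ccc(Br)c(OCOC)c1
F5 | step 4 | [3-bromo-2,6-bis(methoxymethoxy)phenyl]lithium | [Li]c1c(OCOC)ccc(Br)c1OCOC
F6 | step 4 | 1-bromo-2,4-bis(methoxymethoxy)-3-(3-methylbut-2-en-1-yl)benzene | COCOc1ccc(Br)c(OCOC)c1CC=C(C)C
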